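**Retrosynthetic overview**

1. The last disconnection is the C7–CH2–C3' methylene bridge: diol 16 (ring A complete), pyrone 20 and one CH2 unit are joined by a Mannich-type coupling.
2. The strategy rests on ring A, the benzene ring of the dihydrobenzofuran. C5 and C7 each lie between two oxygen-bearing carbons (C4/C6 and C6/C7a), so an electrophile cannot choose between them. The C5 acyl carbon and the C6 oxygen are neighbours, so isobutyric acid delivers both across a C5–C6 aryne (12 → 15).
3. Silyl triflate 12 comes from 3,5-bis(benzyloxy)phenol. Its single MOM ether (future C4–O) directs SiMe3 and then prenyl to its two ortho carbons (future C5 and C3a), so C7 is never functionalised and no acid is used while silicon is on the ring.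
4. Ring order: ring A is purchased. The dihydrofuran ring is closed by 5-exo phenoxide opening of a Shi epoxide (sets C2); the second freed phenol becomes the triflate and dehydration gives the isopropenyl group. The pyrone ring is made separately from 3-pentanone and malonyl dichloride and attached last.

Key step: step 8

Remark: 1 and the L-fructose-derived Shi ketone are taken as purchasable, and every aryl–SiMe3 compound on the oxygenated ring (4 to 12) is worked up under neutral or basic conditions because such silanes protodesilylate readily with acid.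

**Route**

Step 1
Reactants: 1 3,5-bis(benzyloxy)phenol
Product: 2 1,3-bis(benzyloxy)-5-(methoxymethoxy)benzene
Conditions: NaH, THF–DMF, 0 °C; MOMCl, 0 °C to rt
Reagents that add atoms: chloromethyl methyl ether (MOMCl), COCCl
Why: Williamson-type O-alkylation of the sodium phenoxide by the α-chloro ether installs the MOM acetal, the only chelating ortho-director in the molecule.

Step 2
Reactants: 2 1,3-bis(benzyloxy)-5-(methoxymethoxy)benzene
Product: 4 [2,4-bis(benzyloxy)-6-(methoxymethoxy)phenyl]trimethylsilane, via aryllithium 3 (not isolated)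
Conditions: n-BuLi, Et2O, 0 °C; TMSCl, −78 °C to rt
Reagents that add atoms: chlorotrimethylsilane (TMSCl), C[Si](C)(C)Cl
Why: Directed ortho-metalation, in which the bidentate MOM group should deliver n-BuLi to its own ortho C–H rather than to the C–H between the two non-chelating benzyl ethers, followed by C-silylation of the aryllithium.

Step 3
Reactants: 4 [2,4-bis(benzyloxy)-6-(methoxymethoxy)phenyl]trimethylsilane; 5 prenyl bromide (1-bromo-3-methylbut-2-ene)
Product: 7 [4,6-bis(benzyloxy)-2-(methoxymethoxy)-3-(3-methylbut-2-en-1-yl)phenyl]trimethylsilane, via aryllithium 6 (not isolated)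
Conditions: n-BuLi, THF, 0 °C; CuBr·SMe2 (10 mol %), then 5, −78 °C to rt
Reagents that add atoms: none
Why: A second directed ortho-metalation at the only remaining position ortho to the MOM group, then copper-catalysed SN2 allylation at the primary carbon of prenyl bromide, places silicon and prenyl on the two carbons flanking the MOM-bearing carbon (future C5 and C3a).

Step 4
Reactants: 7 [4,6-bis(benzyloxy)-2-(methoxymethoxy)-3-(3-methylbut-2-en-1-yl)phenyl]trimethylsilane
Product: 8 {4,6-bis(benzyloxy)-3-{[(2S)-3,3-dimethyloxiran-2-yl]methyl}-2-(methoxymethoxy)phenyl}trimethylsilane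
Conditions: 1,2:4,5-di-O-isopropylidene-β-L-erythro-2,3-hexodiulo-2,6-pyranose (ent-Shi ketone, 30 mol %), Oxone (2KHSO5·KHSO4·K2SO4), K2CO3, Bu4NHSO4, MeCN–DMM–aq. Na2B4O7 buffer (pH about 10.5), 0 °C
Reagents that add atoms: potassium peroxymonosulfate (active component of Oxone), [K+].[O-]S(=O)(=O)OO
Why: Shi asymmetric epoxidation of the trisubstituted prenyl alkene through the spiro dioxirane transition state; the D-fructose-derived ketone gives the (R)-epoxide of R–CH2–CH=CMe2 alkenes, so its enantiomer should set the (S) centre needed here, and the basic buffer protects the aryl–Si bond.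

Step 5
Reactants: 8 {4,6-bis(benzyloxy)-3-{[(2S)-3,3-dimethyloxiran-2-yl]methyl}-2-(methoxymethoxy)phenyl}trimethylsilane
Product: 10 (2R)-2-(2-hydroxypropan-2-yl)-4-(methoxymethoxy)-5-(trimethylsilyl)-2,3-dihydro-1-benzofuran-6-ol, via bis-phenol epoxide 9 (not isolated)
Conditions: H2 (1 atm), Pd/C, NaHCO3, EtOAc–MeOH, rt; filter; K2CO3, MeOH, rt
Reagents that add atoms: none
Why: Hydrogenolysis of both aryl benzyl ethers (no alkene is present at this stage) frees two phenols, and the phenoxide ortho to the side chain opens the epoxide by 5-exo-tet SN2 attack at the secondary carbon with inversion, turning the (S)-epoxide into (R)-C2 of the dihydrofuran ring, while the distal phenol cannot reach the epoxide.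

Step 6
Reactants: 10 (2R)-2-(2-hydroxypropan-2-yl)-4-(methoxymethoxy)-5-(trimethylsilyl)-2,3-dihydro-1-benzofuran-6-ol
Product: 11 (2R)-2-(2-hydroxypropan-2-yl)-4-(methoxymethoxy)-5-(trimethylsilyl)-2,3-dihydro-1-benzofuran-6-yl trifluoromethanesulfonate
Conditions: PhNTf2, DBU, MeCN, rt to 40 °C
Reagents that add atoms: N-phenylbis(trifluoromethanesulfonimide) (PhNTf2), O=S(=O)(N(c1ccccc1)S(=O)(=O)C(F)(F)F)C(F)(F)F
Why: Chemoselective O-sulfonylation of the phenoxide by the mild triflyl donor leaves the tertiary alcohol untouched, and the basic, fluoride-free medium neither protodesilylates the ring nor triggers aryne formation.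

Step 7
Reactants: 11 (2R)-2-(2-hydroxypropan-2-yl)-4-(methoxymethoxy)-5-(trimethylsilyl)-2,3-dihydro-1-benzofuran-6-yl trifluoromethanesulfonate
Product: 12 (2R)-4-(methoxymethoxy)-2-(prop-1-en-2-yl)-5-(trimethylsilyl)-2,3-dihydro-1-benzofuran-6-yl trifluoromethanesulfonate
Conditions: Burgess reagent (methyl N-(triethylammoniosulfonyl)carbamate), toluene, 60 °C
Reagents that add atoms: none
Why: Burgess dehydration (syn Ei elimination of the sulfamate ester) of the tertiary alcohol should favour the isopropenyl group, because six methyl hydrogens compete with the single, inductively deactivated C2–H, and the neutral conditions leave the silyl triflate and the C2 stereocentre alone.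

Step 8
Reactants: 12 (2R)-4-(methoxymethoxy)-2-(prop-1-en-2-yl)-5-(trimethylsilyl)-2,3-dihydro-1-benzofuran-6-yl trifluoromethanesulfonate; 13 isobutyric acid
Product: 15 1-[(2R)-6-hydroxy-4-(methoxymethoxy)-2-(prop-1-en-2-yl)-2,3-dihydro-1-benzofuran-5-yl]-2-methylpropan-1-one, via aryne 14 (not isolated)
Conditions: 13 (1.2 equiv) premixed with CsF (4 equiv), THF; then 12, 125 °C, sealed tube
Reagents that add atoms: none
Why: Fluoride attacks silicon and the C6 triflate leaves, giving aryne 14 with the strained bond between C5 and C6 of ring A. Cesium isobutyrate adds through oxygen at C6, the aryne carbon remote from the C4 OMOM group, because that terminus is the more linear one of the distorted aryne and the negative charge then develops at C5 beside the electron-withdrawing C4–O bond. The C5 aryl anion attacks the neighbouring ester carbonyl through a transient four-membered alkoxide that collapses to the ketone and the C6 phenoxide, so C6–O and C5–C(=O) form in one operation; this is the known insertion of arynes from o-silylaryl triflates into the C–O bond of carboxylic acids (a formal anionic Fries shift). No ring is closed and no stereocentre is created, and C2 is untouched because the medium holds no strong base or Lewis acid that could ionise the allylic C2–O bond. The step needs regioselectivity (oxygen to C6, acyl to C5), secured by the C4 alkoxy group, and acyl transfer faster than protonation of the C5 anion, favoured by aprotic THF at high temperature with the acid held as its cesium salt.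

Step 9
Reactants: 15 1-[(2R)-6-hydroxy-4-(methoxymethoxy)-2-(prop-1-en-2-yl)-2,3-dihydro-1-benzofuran-5-yl]-2-methylpropan-1-one
Product: 16 1-[(2R)-4,6-dihydroxy-2-(prop-1-en-2-yl)-2,3-dihydro-1-benzofuran-5-yl]-2-methylpropan-1-one
Conditions: HCl (1.25 M in MeOH), MeOH, 0 °C to rt
Reagents that add atoms: none
Why: Acid-catalysed acetal methanolysis of the MOM ether, safe now that silicon has left the ring, frees the C4 phenol, and dilute acid at room temperature should spare the isopropenyl group and the allylic C2–O bond.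

Step 10
Reactants: 17 3-pentanone
Product: 18 (Z)-trimethyl(pent-2-en-3-yloxy)silane
Conditions: TMSCl, Et3N, DMF, 80 °C
Reagents that add atoms: chlorotrimethylsilane (TMSCl), C[Si](C)(C)Cl
Why: Thermodynamic silyl enol ether formation on a symmetrical ketone raises no regiochemical question; the Z isomer is expected to predominate and either geometry serves in the next step.

Step 11
Reactants: 18 (Z)-trimethyl(pent-2-en-3-yloxy)silane; 19 malonyl dichloride
Product: 20 6-ethyl-4-hydroxy-5-methyl-2H-pyran-2-one
Conditions: Et2O, −78 °C to rt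
Reagents that add atoms: none
Why: C-acylation of the silyl enol ether by one acid chloride, then O-acylation (lactonisation) of the resulting enol by the second, builds the 4-hydroxy-2-pyrone ring in one operation (Effenberger pyrone synthesis).

Step 12
Reactants: 16 1-[(2R)-4,6-dihydroxy-2-(prop-1-en-2-yl)-2,3-dihydro-1-benzofuran-5-yl]-2-methylpropan-1-one; 20 6-ethyl-4-hydroxy-5-methyl-2H-pyran-2-one
Product: 22 6-ethyl-3-{[(2R)-4,6-dihydroxy-5-(2-methylpropanoyl)-2-(prop-1-en-2-yl)-2,3-dihydro-1-benzofuran-7-yl]methyl}-4-hydroxy-5-methyl-2H-pyran-2-one, via Mannich base 21 (not isolated)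
Conditions: 20, Me2N=CH2+ I− (1.0 equiv), MeCN, rt; then 16, 50 °C
Reagents that add atoms: N,N-dimethylmethyleneiminium iodide (Eschenmoser's salt), C=[N+](C)C.[I-]
Why: Mannich aminomethylation of the pyrone at C3', loss of dimethylamine to the 3-methylene-pyran-2,4-dione and Michael-type attack by C7, the only unsubstituted carbon of ring A, should form the methylene bridge without touching the stereocentre.

**Compound list**

1 | 3,5-bis(benzyloxy)phenol | Oc1cc(OCc2ccccc2)cc(OCc2ccccc2)c1 | starting material
2 | 1,3-bis(benzyloxy)-5-(methoxymethoxy)benzene | COCOc1cc(OCc2ccccc2)cc(OCc2ccccc2)c1 | intermediate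
3 | [2,4-bis(benzyloxy)-6-(methoxymethoxy)phenyl]lithium | [Li]c1c(OCOC)cc(OCc2ccccc2)cc1OCc1ccccc1 | intermediate
4 | [2,4-bis(benzyloxy)-6-(methoxymethoxy)phenyl]trimethylsilane | COCOc1cc(OCc2ccccc2)cc(OCc2ccccc2)c1[Si](C)(C)C | intermediate
5 | prenyl bromide (1-bromo-3-methylbut-2-ene) | CC(C)=CCBr | starting material
6 | [4,6-bis(benzyloxy)-2-(methoxymethoxy)-3-(trimethylsilyl)phenyl]lithium | [Li]c1c(OCOC)c([Si](C)(C)C)c(OCc2ccccc2)cc1OCc1ccccc1 | intermediate
7 | [4,6-bis(benzyloxy)-2-(methoxymethoxy)-3-(3-methylbut-2-en-1-yl)phenyl]trimethylsilane | COCOc1c(CC=C(C)C)c(OCc2ccccc2)cc(OCc2ccccc2)c1[Si](C)(C)C | intermediate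
8 | {4,6-bis(benzyloxy)-3-{[(2S)-3,3-dimethyloxiran-2-yl]methyl}-2-(methoxymethoxy)phenyl}trimethylsilane | CC1(C)O[C@H]1Cc1c(OCOC)c([Si](C)(C)C)c(OCc2ccccc2)cc1OCc1ccccc1 | intermediate
9 | 4-{[(2S)-3,3-dimethyloxiran-2-yl]methyl}-5-(methoxymethoxy)-6-(trimethylsilyl)benzene-1,3-diol | CC1(C)O[C@H]1Cc1c(OCOC)c([Si](C)(C)C)c(O)cc1O | intermediate
10 | (2R)-2-(2-hydroxypropan-2-yl)-4-(methoxymethoxy)-5-(trimethylsilyl)-2,3-dihydro-1-benzofuran-6-ol | CC(C)(O)[C@H]1Cc2c(OCOC)c([Si](C)(C)C)c(O)cc2O1 | intermediate
11 | (2R)-2-(2-hydroxypropan-2-yl)-4-(methoxymethoxy)-5-(trimethylsilyl)-2,3-dihydro-1-benzofuran-6-yl trifluoromethanesulfonate | CC(C)(O)[C@H]1Cc2c(OCOC)c([Si](C)(C)C)c(OS(=O)(=O)C(F)(F)F)cc2O1 | intermediate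
12 | (2R)-4-(methoxymethoxy)-2-(prop-1-en-2-yl)-5-(trimethylsilyl)-2,3-dihydro-1-benzofuran-6-yl trifluoromethanesulfonate | C=C(C)[C@H]1Cc2c(OCOC)c([Si](C)(C)C)c(OS(=O)(=O)C(F)(F)F)cc2O1 | intermediate
13 | isobutyric acid | CC(C)C(=O)O | starting material
14 | (2R)-5,6-didehydro-4-(methoxymethoxy)-2-(prop-1-en-2-yl)-2,3-dihydro-1-benzofuran (C5–C6 aryne) | C=C(C)[C@H]1CC2=C(OCOC)C#CC=C2O1 | intermediate
15 | 1-[(2R)-6-hydroxy-4-(methoxymethoxy)-2-(prop-1-en-2-yl)-2,3-dihydro-1-benzofuran-5-yl]-2-methylpropan-1-one | C=C(C)[C@H]1Cc2c(OCOC)c(C(=O)C(C)C)c(O)cc2O1 | intermediate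
16 | 1-[(2R)-4,6-dihydroxy-2-(prop-1-en-2-yl)-2,3-dihydro-1-benzofuran-5-yl]-2-methylpropan-1-one | C=C(C)[C@H]1Cc2c(O)c(C(=O)C(C)C)c(O)cc2O1 | intermediate
17 | 3-pentanone | CCC(=O)CC | starting material
18 | (Z)-trimethyl(pent-2-en-3-yloxy)silane | C/C=C(\O[Si](C)(C)C)CC | intermediate
19 | malonyl dichloride | O=C(Cl)CC(=O)Cl | starting material
20 | 6-ethyl-4-hydroxy-5-methyl-2H-pyran-2-one | CCc1oc(=O)cc(O)c1C | intermediate
21 | 3-[(dimethylamino)methyl]-6-ethyl-4-hydroxy-5-methyl-2H-pyran-2-one | CCc1oc(=O)c(CN(C)C)c(O)c1C | intermediate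
22 | 6-ethyl-3-{[(2R)-4,6-dihydroxy-5-(2-methylpropanoyl)-2-(prop-1-en-2-yl)-2,3-dihydro-1-benzofuran-7-yl]methyl}-4-hydroxy-5-methyl-2H-pyran-2-one (CNP0206652.1) | C=C(C)[C@H]1Cc2c(O)c(C(=O)C(C)C)c(O)c(Cc3c(O)c(C)c(CC)oc3=O)c2O1 | target

**Step count and risks**

Total step count: 12. Longest linear sequence: 10 (steps 1 to 9 and 12, from 1).

Steps most likely to fail:

Step 8. The C5 aryl anion may be protonated before it reaches the ester carbonyl, which stops the sequence at simple O-arylation of the acid. The aryne may also be consumed by fluoride or by an ene reaction with the isopropenyl group of a second molecule, or the acid may protodesilylate the precursor before fluoride acts.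

The fallback sets out from 10 and returns at 15. The phenol of 10 is acylated (isobutyryl chloride, Et3N, CH2Cl2, 0 °C) to (2R)-2-(2-hydroxypropan-2-yl)-4-(methoxymethoxy)-5-(trimethylsilyl)-2,3-dihydro-1-benzofuran-6-yl 2-methylpropanoate F1. ICl (CH2Cl2, −78 °C) then exchanges silicon for iodine at the same carbon (ipso-iododesilylation, run before any alkene is present) to give (2R)-2-(2-hydroxypropan-2-yl)-5-iodo-4-(methoxymethoxy)-2,3-dihydro-1-benzofuran-6-yl 2-methylpropanoate F2. Burgess dehydration gives (2R)-5-iodo-4-(methoxymethoxy)-2-(prop-1-en-2-yl)-2,3-dihydro-1-benzofuran-6-yl 2-methylpropanoate F3. Iodine–lithium exchange (n-BuLi, THF, −100 °C) then generates the same C5 anion beside the C6 ester under strictly aprotic conditions, so the 1,3 O-to-C acyl shift (anionic Fries type) should deliver 15.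

Step 7. Elimination may run toward C2–H and give the ring enol ether, which would also erase the stereocentre, or the tertiary sulfamate may ionise.

The fallback sets out from 8 and returns at 12, and avoids any dehydration. Base-induced isomerisation of the epoxide with Et2Al(TMP) (from Et2AlCl and LiTMP, toluene, 0 °C) removes a methyl hydrogen and leaves the C–O bond at the stereocentre intact, giving (2S)-1-[4,6-bis(benzyloxy)-2-(methoxymethoxy)-3-(trimethylsilyl)phenyl]-3-methylbut-3-en-2-ol F4. Reductive debenzylation with lithium 4,4'-di-tert-butylbiphenylide (LiDBB, THF, −78 °C), which spares the alkene, gives 4-[(2S)-2-hydroxy-3-methylbut-3-en-1-yl]-5-(methoxymethoxy)-6-(trimethylsilyl)benzene-1,3-diol F5. Mitsunobu cycloetherification (PPh3, DIAD, THF, 0 °C) closes the dihydrofuran ring with inversion to (2R)-4-(methoxymethoxy)-2-(prop-1-en-2-yl)-5-(trimethylsilyl)-2,3-dihydro-1-benzofuran-6-ol F6. Triflation as in step 6 gives 12.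

Step 2. Lithiation may leak to the C–H between the two benzyloxy groups, or to a benzylic O–CH2 followed by Wittig rearrangement; the same control is relied on again in step 3.

The fallback sets out from 1 and returns at 4. 1 is converted (ClCONEt2, NaH, THF) into 3,5-bis(benzyloxy)phenyl diethylcarbamate F7, whose carbamate outranks every ether as a director. s-BuLi/TMEDA (THF, −78 °C) then TMSCl gives 3,5-bis(benzyloxy)-2-(trimethylsilyl)phenyl diethylcarbamate F8. Reductive carbamate cleavage with Cp2Zr(H)Cl (THF, rt) gives 3,5-bis(benzyloxy)-2-(trimethylsilyl)phenol F9, and NaH/MOMCl as in step 1 gives 4.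

Further compounds
F1 | step 8 | (2R)-2-(2-hydroxypropan-2-yl)-4-(methoxymethoxy)-5-(trimethylsilyl)-2,3-dihydro-1-benzofuran-6-yl 2-methylpropanoate | CC(C)(O)[C@H]1Cc2c(OCOC)c([Si](C)(C)C)c(OC(=O)C(C)C)cc2O1
F2 | step 8 | (2R)-2-(2-hydroxypropan-2-yl)-5-iodo-4-(methoxymethoxy)-2,3-dihydro-1-benzofuran-6-yl 2-methylpropanoate | CC(C)(O)[C@H]1Cc2c(OCOC)c(I)c(OC(=O)C(C)C)cc2O1
F3 | step 8 | (2R)-5-iodo-4-(methoxymethoxy)-2-(prop-1-en-2-yl)-2,3-dihydro-1-benzofuran-6-yl 2-methylpropanoate | C=C(C)[C@H]1Cc2c(OCOC)c(I)c(OC(=O)C(C)C)cc2O1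
F4 | step 7 | (2S)-1-[4,6-bis(benzyloxy)-2-(methoxymethoxy)-3-(trimethylsilyl)phenyl]-3-methylbut-3-en-2-ol | C=C(C)[C@@H](O)Cc1c(OCOC)c([Si](C)(C)C)c(OCc2ccccc2)cc1OCc1ccccc1
F5 | step 7 | 4-[(2S)-2-hydroxy-3-methylbut-3-en-1-yl]-5-(methoxymethoxy)-6-(trimethylsilyl)benzene-1,3-diol | C=C(C)[C@@H](O)Cc1c(OCOC)c([Si](C)(C)C)c(O)cc1O
F6 | step 7 | (2R)-4-(methoxymethoxy)-2-(prop-1-en-2-yl)-5-(trimethylsilyl)-2,3-dihydro-1-benzofuran-6-ol | C=C(C)[C@H]1Cc2c(OCOC)c([Si](C)(C)C)c(O)cc2O1
F7 | step 2 | 3,5-bis(benzyloxy)phenyl diethylcarbamate | CCN(CC)C(=O)Oc1cc(OCc2ccccc2)cc(OCc2ccccc2)c1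
F8 | step 2 | 3,5-bis(benzyloxy)-2-(trimethylsilyl)phenyl diethylcarbamate | CCN(CC)C(=O)Oc1cc(OCc2ccccc2)cc(OCc2ccccc2)c1[Si](C)(C)C
F9 | step 2 | 3,5-bis(benzyloxy)-2-(trimethylsilyl)phenol | Oc1cc(OCc2ccccc2)cc(OCc2ccccc2)c1[Si](C)(C)C
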